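The runs are simulated with constants of no real substance; scatter was added.

the same everywhere: substrate 0.10 M
- Wednesday's: solid reagent 0.095 M; the very flask that is asked about, followed so far
- Saturday's: solid reagent 0.064 M; run made earlier
- flask: solid reagent 0.0950 M; time 12 h

| run | time / h | target / % |
|---|---|---|
| Wednesday's | 3.00 | 21.4 |
| Wednesday's | 4.00 | 34.9 |
| Wednesday's | 5.00 | 44.1 |
| Wednesday's | 6.00 | 49.4 |
| Saturday's | 3.00 | 23.1 |
| Saturday's | 5.00 | 34.4 |
| Saturday's | 8.00 | 46.6 |
| Saturday's | 12.0 | 54.1 |

(readings scatter by 1 percentage point)

* time, not beyond 12 h, at which the flask holds most target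
* the amount of target, in percent of the substrate charged, at that time

- solid reagent is a solid; its amount is given per volume of the solution
- at the start none of the solid reagent is in solution

Solid reagent to substrate stands at 0.950 in Wednesday's flask and 0.640 in Saturday's run. If one of each makes one target, solid reagent is the limiting reagent, so I keep the books on it. At 3.00 h the two runs read 21.4% and 23.1% despite unequal charges, so I treat the early hours as dissolving and open the ledger later, assuming the charge is in solution by then.

u = solid reagent charged − [target]
v = substrate charged − [target]
gain of [target] = k·u·v, so ln(v/u) grows by k·(v − u)·time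

Saturday's readings from 5.00 h to 12.0 h give 2.93 L mol⁻¹ h⁻¹, my pairing constant, the gain of target per unit of u times v. The stretch to 8.00 h reads 3.01 L mol⁻¹ h⁻¹, so I book no loss of target.

Opening Wednesday's ledger at 6.00 h, the gain stays positive, so my peak lies at 12 h, with 71.4%.

The forecast, which differs, says 52% at 7.5 h, on the suggestion that “excess reagent is starting to attack the target”.

The flask gives 69.9% at 12.0 h, 1.5 percentage points under my figure.

    solid reagent ⇌ partner, rate k1*(cs1 - [partner]) while solid is left; crystals form when [partner] > cs1 (solubility = 0.0850 M, k = 1.40 × 10⁻⁴ s⁻¹)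
    partner + intermediate → target (k = 7.20 × 10⁻⁴ L mol⁻¹ s⁻¹)
    substrate → intermediate (k = 9.30 × 10⁻⁴ s⁻¹)

In the flask at 12.0 h, the half-life of intermediate by its step with partner is 11 h, far longer than the 0.21 h of substrate by its step to intermediate at 0.207 h. With [partner] at 0.0251 M and intermediate at 30.1% in the flask at that same time, 2.93 L mol⁻¹ h⁻¹ still books a gain of 0.00222 M h⁻¹. For the flask charged with 0.038 M, whose ratio allows 38.0%, a ledger opened at time zero with the charge taken as dissolved gives 35.2% by 12 h; the computed target there is 34.0%.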